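Ring A of the target (C4a, C5–C8, C8a) carries 5-OH, 7-O and 8-prenyl in a meta-dioxygenated pattern and shares the C4a–C8a bond with the pyranone ring C. It is grown in one operation on a preformed 2-aryloxy-4-pyranone. A photochemical Wolff rearrangement of an α-prenyl diazo ketone gives a pyranonyl ketene that adds a siloxyalkyne and, by [2+2] cycloaddition, 4π opening and 6π closure, forms C8–C8a, C7–C8, C5–C6 and C4a–C5. The precursor is a 6-(4-methoxyphenoxy)-4-pyranone carrying a 2-diazo-5-methylhex-4-enoyl group at C2, made from a methylthio-pyranone ester. Fluoride desilylation then gives the target.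

Key step: step 8

Remark: the target has no stereocentre and no stereogenic double bond (the prenyl alkene carries two identical methyl groups), so it is achiral and the route needs no enantiocontrol.

Step 1
Reactants: 1 4,4-bis(methylsulfanyl)but-3-en-2-one; 2 diethyl oxalate
Product: 4 ethyl 6-(methylsulfanyl)-4-oxo-4H-pyran-2-carboxylate, via open-chain diketo ester 3 (not isolated)
Conditions: LiHMDS (2.1 equiv), THF, −78 → 0 °C; 1 M HCl; then TsOH·H2O (cat.), PhMe, 80 °C
Reagents that add atoms: none
Why: Crossed Claisen condensation (1 can enolize only at its methyl group and the oxalate has no α-hydrogen) gives the 2,4-diketo ester, whose C2 enol oxygen then closes the pyranone by acid-promoted conjugate addition to the ketene dithioacetal carbon and loss of methanethiol, as in pyranone formation from 1,3,5-tricarbonyl compounds.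

Step 2
Reactants: 4 ethyl 6-(methylsulfanyl)-4-oxo-4H-pyran-2-carboxylate
Product: 5 N-methoxy-N-methyl-6-(methylsulfanyl)-4-oxo-4H-pyran-2-carboxamide
Conditions: MeNH(OMe)·HCl (1.5 equiv), i-PrMgCl (3 equiv), THF, −20 °C
Reagents that add atoms: N,O-dimethylhydroxylamine hydrochloride, CNOC.Cl
Why: Aminolysis of the ester by the preformed chloromagnesium amide (Weinreb amide formation) is done at the robust sulfide stage, where the activated ester is far more electrophilic than the vinylogous thioester carbon.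

Step 3
Reactants: 5 N-methoxy-N-methyl-6-(methylsulfanyl)-4-oxo-4H-pyran-2-carboxamide
Product: 6 N-methoxy-N-methyl-6-(methylsulfonyl)-4-oxo-4H-pyran-2-carboxamide
Conditions: mCPBA (2.3 equiv), CH2Cl2, 0 °C → rt
Reagents that add atoms: 3-chloroperoxybenzoic acid (mCPBA), OOC(=O)c1cccc(Cl)c1
Why: Peracid oxidation of the sulfide to the sulfone is placed before any alkene enters the molecule; the electron-poor pyranone double bonds and the N-methoxy amide are inert to mCPBA.

Step 4
Reactants: 6 N-methoxy-N-methyl-6-(methylsulfonyl)-4-oxo-4H-pyran-2-carboxamide; 7 4-methoxyphenol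
Product: 8 N-methoxy-6-(4-methoxyphenoxy)-N-methyl-4-oxo-4H-pyran-2-carboxamide
Conditions: K2CO3, MeCN, 0 °C → rt
Reagents that add atoms: none
Why: Addition–elimination (vinylogous acyl substitution) at the sulfonyl-bearing carbon β to the ring carbonyl, with methanesulfinate as leaving group, is the standard entry to 2-aryloxy-4-pyranones and 2-aryloxychromones.

Step 5
Reactants: 8 N-methoxy-6-(4-methoxyphenoxy)-N-methyl-4-oxo-4H-pyran-2-carboxamide; 9 5-bromo-2-methylpent-2-ene
Product: 11 2-(4-methoxyphenoxy)-6-(5-methylhex-4-enoyl)-4H-pyran-4-one, via homoprenylmagnesium bromide 10 (not isolated)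
Conditions: 9, Mg, THF, rt; then 8 (Grignard 1.15 equiv added slowly), THF, −78 °C; cold 1 M HCl
Reagents that add atoms: none
Why: Weinreb ketone synthesis; at −78 °C the amide carbonyl, activated by the electron-poor ring, should be attacked faster than the vinylogous carbonate, and the magnesium chelate of the tetrahedral adduct prevents over-addition.

Step 6
Reactants: 11 2-(4-methoxyphenoxy)-6-(5-methylhex-4-enoyl)-4H-pyran-4-one
Product: 13 2-diazo-1-[6-(4-methoxyphenoxy)-4-oxo-4H-pyran-2-yl]-5-methylhex-4-en-1-one, via trifluoroacetyl diketone 12 (not isolated)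
Conditions: LiHMDS, THF, −78 °C; CF3CO2CH2CF3, −78 °C; 1 M HCl work-up; then p-ABSA, Et3N, H2O (1 equiv), MeCN, rt
Reagents that add atoms: 4-acetamidobenzenesulfonyl azide (p-ABSA), CC(=O)Nc1ccc(cc1)S(=O)(=O)N=[N+]=[N-]; 2,2,2-trifluoroethyl trifluoroacetate, O=C(OCC(F)(F)F)C(F)(F)F (its CF3CO group appears only in 12)
Why: Detrifluoroacetylative (Regitz-type) diazo transfer: the only enolizable position, the α-CH2, is trifluoroacetylated and the activated 1,3-diketone takes up the diazo group with loss of the trifluoroacetyl group, so the α-carbon becomes the diazo carbon and keeps its 3-methylbut-2-enyl substituent.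

Step 7
Reactants: 14 acetylene; 15 triisopropylsilyl trifluoromethanesulfonate
Product: 18 ethynyloxy(triisopropyl)silane, via lithium acetylide 16 (not isolated), via lithium ethynolate 17 (not isolated)
Conditions: 14 (excess), n-BuLi, THF, −78 °C; t-BuOOLi (t-BuOOH + LiHMDS), −78 → −10 °C; 15, −78 → 0 °C; pentane, cold aq. NaHCO3
Reagents that add atoms: tert-butyl hydroperoxide, CC(C)(C)OO
Why: Electrophilic oxygen transfer from lithium tert-butyl peroxide to a lithium acetylide is an established route from terminal alkynes to ynolates, and the bulky silyl triflate should silylate the ynolate on oxygen and not on carbon.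

Step 8
Reactants: 13 2-diazo-1-[6-(4-methoxyphenoxy)-4-oxo-4H-pyran-2-yl]-5-methylhex-4-en-1-one; 18 ethynyloxy(triisopropyl)silane
Product: 23 5-hydroxy-2-(4-methoxyphenoxy)-8-(3-methylbut-2-enyl)-7-(triisopropylsilyloxy)chromen-4-one, via pyranonyl ketene 19 (not isolated), via siloxycyclobutenone 20 (not isolated), via dienylketene 21 (not isolated), via 4aH-chromenedione 22 (not isolated)
Conditions: 18 (2 equiv), degassed ClCH2CH2Cl, 440 nm LEDs, rt until N2 evolution ends; then 80 °C
Reagents that add atoms: none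
Why: Proposed new method: visible-light excitation of the diazo chromophore expels N2 and the pyranonyl group migrates from the ketone carbon to the diazo carbon (Wolff rearrangement, C8–C8a) to give ketene 19, a vinylketene because its α-carbon is conjugated with the pyranone C2=C3 bond (future C8a=C4a); [2+2] cycloaddition with the siloxyalkyne (C5–C6 and C7–C8) gives cyclobutenone 20, reversible 4π electrocyclic opening gives dienylketene 21, and thermal disrotatory 6π electrocyclization closes the six-membered ring A through C4a–C5, after which enolization of the 4aH-dione 22 gives phenol 23. The closest known reaction type is the photochemical Danheiser benzannulation of aryl and heteroaryl α-diazo ketones with siloxyalkynes, and the new element is a 4-pyranone C=C bond as the terminus of the 6π closure; it should be a better partner than a benzene ring, because only the weak cross-conjugation of the pyranone is interrupted and the 4a-H that must be lost lies between two carbonyl groups. The one selectivity required is the regiochemistry of the [2+2] step, which the polarization of the ynol ether secures: its nucleophilic CH terminus bonds to the ketene carbonyl carbon, so the former ketone carbon becomes C5–OH, the alkyne carbons C6–H and C7–OSi, and the former diazo carbon C8 with its prenyl group. No stereocentre is created, and because the ring opening of 20 is reversible both geometries of 21 drain through the isomer that has the pyranone cis to the ketene. Irradiation at 440 nm, where the pyranone and the aryl ether should be transparent, avoids the short-wavelength photochemistry of 4-pyranones, and the one-carbon tether keeps the prenyl alkene from trapping the carbene or the ketene.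

Step 9
Reactants: 23 5-hydroxy-2-(4-methoxyphenoxy)-8-(3-methylbut-2-enyl)-7-(triisopropylsilyloxy)chromen-4-one
Product: 24 5,7-dihydroxy-2-(4-methoxyphenoxy)-8-(3-methylbut-2-enyl)chromen-4-one
Conditions: TBAF, AcOH (1:1), THF, 0 °C
Reagents that add atoms: none
Why: Fluoride-induced cleavage of the aryl silyl ether, buffered with acetic acid so that neither fluoride nor the liberated 7-phenoxide attacks the aryloxy-bearing C2, should leave the prenyl group, the 2-aryloxy linkage and the chelated 5-OH untouched.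

Compound list
1 | 4,4-bis(methylsulfanyl)but-3-en-2-one | CC(=O)C=C(SC)SC | starting material
2 | diethyl oxalate | CCOC(=O)C(=O)OCC | starting material
3 | ethyl 6,6-bis(methylsulfanyl)-2,4-dioxohex-5-enoate (open-chain diketo ester, largely enolized, not isolated) | CCOC(=O)C(=O)CC(=O)C=C(SC)SC | intermediate
4 | ethyl 6-(methylsulfanyl)-4-oxo-4H-pyran-2-carboxylate | CCOC(=O)c1cc(=O)cc(SC)o1 | intermediate
5 | N-methoxy-N-methyl-6-(methylsulfanyl)-4-oxo-4H-pyran-2-carboxamide | CON(C)C(=O)c1cc(=O)cc(SC)o1 | intermediate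
6 | N-methoxy-N-methyl-6-(methylsulfonyl)-4-oxo-4H-pyran-2-carboxamide | CON(C)C(=O)c1cc(=O)cc(S(C)(=O)=O)o1 | intermediate
7 | 4-methoxyphenol | COc1ccc(O)cc1 | starting material
8 | N-methoxy-6-(4-methoxyphenoxy)-N-methyl-4-oxo-4H-pyran-2-carboxamide | CON(C)C(=O)c1cc(=O)cc(Oc2ccc(OC)cc2)o1 | intermediate
9 | 5-bromo-2-methylpent-2-ene | CC(C)=CCCBr | starting material
10 | (4-methylpent-3-en-1-yl)magnesium bromide (not isolated) | CC(C)=CCC[Mg]Br | intermediate
11 | 2-(4-methoxyphenoxy)-6-(5-methylhex-4-enoyl)-4H-pyran-4-one | COc1ccc(Oc2cc(=O)cc(C(=O)CCC=C(C)C)o2)cc1 | intermediate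
12 | 4,4,4-trifluoro-1-[6-(4-methoxyphenoxy)-4-oxo-4H-pyran-2-yl]-2-(3-methylbut-2-enyl)butane-1,3-dione (racemic, enolizable, not isolated) | COc1ccc(Oc2cc(=O)cc(C(=O)C(CC=C(C)C)C(=O)C(F)(F)F)o2)cc1 | intermediate
13 | 2-diazo-1-[6-(4-methoxyphenoxy)-4-oxo-4H-pyran-2-yl]-5-methylhex-4-en-1-one | COc1ccc(Oc2cc(=O)cc(C(=O)C(=[N+]=[N-])CC=C(C)C)o2)cc1 | intermediate
14 | acetylene | C#C | starting material
15 | triisopropylsilyl trifluoromethanesulfonate | CC(C)[Si](OS(=O)(=O)C(F)(F)F)(C(C)C)C(C)C | starting material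
16 | lithium acetylide (not isolated) | [Li]C#C | intermediate
17 | lithium ethynolate (not isolated) | [Li+].[O-]C#C | intermediate
18 | ethynyloxy(triisopropyl)silane | C#CO[Si](C(C)C)(C(C)C)C(C)C | intermediate
19 | 2-[6-(4-methoxyphenoxy)-4-oxo-4H-pyran-2-yl]-5-methylhexa-1,4-dien-1-one (pyranonyl ketene, not isolated) | COc1ccc(Oc2cc(=O)cc(C(=C=O)CC=C(C)C)o2)cc1 | intermediate
20 | 4-[6-(4-methoxyphenoxy)-4-oxo-4H-pyran-2-yl]-4-(3-methylbut-2-enyl)-3-(triisopropylsilyloxy)cyclobut-2-en-1-one (racemic, not isolated) | COc1ccc(Oc2cc(=O)cc(C3(CC=C(C)C)C(=O)C=C3O[Si](C(C)C)(C(C)C)C(C)C)o2)cc1 | intermediate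
21 | (3E)-4-[6-(4-methoxyphenoxy)-4-oxo-4H-pyran-2-yl]-7-methyl-3-(triisopropylsilyloxy)octa-1,3,6-trien-1-one (dienylketene, reacting isomer, not isolated) | O=C=C/C(O[Si](C(C)C)(C(C)C)C(C)C)=C(/CC=C(C)C)c1cc(=O)cc(Oc2ccc(OC)cc2)o1 | intermediate
22 | 2-(4-methoxyphenoxy)-8-(3-methylbut-2-enyl)-7-(triisopropylsilyloxy)-4aH-chromene-4,5-dione (racemic, not isolated) | COc1ccc(OC2=CC(=O)C3C(=O)C=C(O[Si](C(C)C)(C(C)C)C(C)C)C(CC=C(C)C)=C3O2)cc1 | intermediate
23 | 5-hydroxy-2-(4-methoxyphenoxy)-8-(3-methylbut-2-enyl)-7-(triisopropylsilyloxy)chromen-4-one | COc1ccc(Oc2cc(=O)c3c(O)cc(O[Si](C(C)C)(C(C)C)C(C)C)c(CC=C(C)C)c3o2)cc1 | intermediate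
24 | 5,7-dihydroxy-2-(4-methoxyphenoxy)-8-(3-methylbut-2-enyl)chromen-4-one | COc1ccc(Oc2cc(=O)c3c(O)cc(O)c(CC=C(C)C)c3o2)cc1 | target

Total step count: 9. Longest linear sequence: 8 steps (steps 1–6, 8 and 9); step 7 is a one-step side branch.

Steps most likely to fail

1. Step 8 (Proposed new method). The carbene may undergo 1,2-hydrogen shift from the adjacent CH2 instead of Wolff migration, the pyranone may be degraded photochemically, or the pyranone C=C bond may be reluctant to enter the 6π closure. The fallback builds the chromone by known chemistry, setting out from 4-methoxyphenol 7 and coming back to the route at 23. Commercial 1-[2,4-bis(benzyloxy)-6-hydroxyphenyl]ethanone F1 is condensed with CS2 (t-BuOK, THF) to 5,7-bis(benzyloxy)-4-hydroxy-2H-chromene-2-thione F2. S-Methylation (MeI, K2CO3, acetone) gives 5,7-bis(benzyloxy)-2-(methylsulfanyl)chromen-4-one F3, and mCPBA gives 5,7-bis(benzyloxy)-2-(methylsulfonyl)chromen-4-one F4. Phenol 7 with K2CO3 displaces the sulfinate to give 5,7-bis(benzyloxy)-2-(4-methoxyphenoxy)chromen-4-one F5, and brief hydrogenolysis (H2, Pd/C) gives 5,7-dihydroxy-2-(4-methoxyphenoxy)chromen-4-one F6. The unchelated 7-OH is silylated (TIPSCl, imidazole) to 5-hydroxy-2-(4-methoxyphenoxy)-7-(triisopropylsilyloxy)chromen-4-one F7. A Mitsunobu reaction with 3-methylbut-2-en-1-ol then gives 2-(4-methoxyphenoxy)-5-(3-methylbut-2-enyloxy)-7-(triisopropylsilyloxy)chromen-4-one F8. Europium(III)-catalysed Claisen rearrangement (Eu(fod)3, NaHCO3, PhCl, 85 °C) to the transient 2-(4-methoxyphenoxy)-6-(2-methylbut-3-en-2-yl)-7-(triisopropylsilyloxy)-6H-chromene-4,5-dione F9, followed by Cope shift to C8 and enolization, should deliver 23. Step 9 follows as in the main route.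

2. Step 7. The monolithium acetylide may disproportionate during the oxygen transfer, silylation may occur at the unhindered carbon terminus instead of oxygen, and the small ynol ether may be lost by evaporation or hydrolysis. The fallback blocks the alkyne terminus with a removable silyl group; it sets out from triisopropylsilyl triflate 15 and comes back at target 24. The known (trimethylsilyl)ketene F10 is deprotonated (n-BuLi, THF, −100 °C) to lithium 2-(trimethylsilyl)ethynolate F11, which 15 silylates on oxygen to give trimethyl[(triisopropylsilyloxy)ethynyl]silane F12, a non-volatile ynol ether. With 13 under the conditions of step 8 it should pass through the 2-trimethylsilyl cyclobutenone F13, the 2-trimethylsilyl dienylketene F14 and the 6-trimethylsilyl 4aH-chromenedione F15 to 5-hydroxy-2-(4-methoxyphenoxy)-8-(3-methylbut-2-enyl)-7-(triisopropylsilyloxy)-6-(trimethylsilyl)chromen-4-one F16. Fluoride with acetic acid should then remove the O-silyl group and, by ipso-protodesilylation of the phloroglucinol-type ring, the C6 silyl group, to give 24.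

3. Step 5. The Grignard reagent may add to the pyranone ring, either by conjugate addition–elimination at the aryloxy-bearing carbon or by attack at the ring carbonyl, in competition with the amide. The fallback changes the order of events so that the organometallic meets a ring without a good leaving group; it sets out from 5 and comes back at 11. Grignard reagent 10 is added to the methylsulfanyl amide 5 (THF, −78 °C) to give 2-(5-methylhex-4-enoyl)-6-(methylsulfanyl)-4H-pyran-4-one F17. Molybdate-catalysed oxidation with H2O2 in EtOH, which spares the trisubstituted alkene, gives 2-(5-methylhex-4-enoyl)-6-(methylsulfonyl)-4H-pyran-4-one F18, and 7 with K2CO3 in MeCN then gives 11.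

Further compounds
F1 | step 8 | 1-[2,4-bis(benzyloxy)-6-hydroxyphenyl]ethanone | CC(=O)c1c(O)cc(OCc2ccccc2)cc1OCc1ccccc1
F2 | step 8 | 5,7-bis(benzyloxy)-4-hydroxy-2H-chromene-2-thione | S=c1cc(O)c2c(OCc3ccccc3)cc(OCc3ccccc3)cc2o1
F3 | step 8 | 5,7-bis(benzyloxy)-2-(methylsulfanyl)chromen-4-one | CSc1cc(=O)c2c(OCc3ccccc3)cc(OCc3ccccc3)cc2o1
F4 | step 8 | 5,7-bis(benzyloxy)-2-(methylsulfonyl)chromen-4-one | CS(=O)(=O)c1cc(=O)c2c(OCc3ccccc3)cc(OCc3ccccc3)cc2o1
F5 | step 8 | 5,7-bis(benzyloxy)-2-(4-methoxyphenoxy)chromen-4-one | COc1ccc(Oc2cc(=O)c3c(OCc4ccccc4)cc(OCc4ccccc4)cc3o2)cc1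
F6 | step 8 | 5,7-dihydroxy-2-(4-methoxyphenoxy)chromen-4-one | COc1ccc(Oc2cc(=O)c3c(O)cc(O)cc3o2)cc1
F7 | step 8 | 5-hydroxy-2-(4-methoxyphenoxy)-7-(triisopropylsilyloxy)chromen-4-one | COc1ccc(Oc2cc(=O)c3c(O)cc(O[Si](C(C)C)(C(C)C)C(C)C)cc3o2)cc1
F8 | step 8 | 2-(4-methoxyphenoxy)-5-(3-methylbut-2-enyloxy)-7-(triisopropylsilyloxy)chromen-4-one | COc1ccc(Oc2cc(=O)c3c(OCC=C(C)C)cc(O[Si](C(C)C)(C(C)C)C(C)C)cc3o2)cc1
F9 | step 8 | 2-(4-methoxyphenoxy)-6-(2-methylbut-3-en-2-yl)-7-(triisopropylsilyloxy)-6H-chromene-4,5-dione (racemic, transient) | COc1ccc(OC2=CC(=O)C3=C(O2)C=C(O[Si](C(C)C)(C(C)C)C(C)C)C(C(C)(C)C=C)C3=O)cc1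
F10 | step 7 | (trimethylsilyl)ketene | C[Si](C)(C)C=C=O
F11 | step 7 | lithium 2-(trimethylsilyl)ethynolate (not isolated) | C[Si](C)(C)C#C[O-].[Li+]
F12 | step 7 | trimethyl[(triisopropylsilyloxy)ethynyl]silane | C[Si](C)(C)C#CO[Si](C(C)C)(C(C)C)C(C)C
F13 | step 7 | 4-[6-(4-methoxyphenoxy)-4-oxo-4H-pyran-2-yl]-4-(3-methylbut-2-enyl)-3-(triisopropylsilyloxy)-2-(trimethylsilyl)cyclobut-2-en-1-one (racemic, transient) | COc1ccc(Oc2cc(=O)cc(C3(CC=C(C)C)C(=O)C([Si](C)(C)C)=C3O[Si](C(C)C)(C(C)C)C(C)C)o2)cc1
F14 | step 7 | (3E)-4-[6-(4-methoxyphenoxy)-4-oxo-4H-pyran-2-yl]-7-methyl-3-(triisopropylsilyloxy)-2-(trimethylsilyl)octa-1,3,6-trien-1-one (transient) | O=C=C([Si](C)(C)C)/C(O[Si](C(C)C)(C(C)C)C(C)C)=C(/CC=C(C)C)c1cc(=O)cc(Oc2ccc(OC)cc2)o1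
F15 | step 7 | 2-(4-methoxyphenoxy)-8-(3-methylbut-2-enyl)-7-(triisopropylsilyloxy)-6-(trimethylsilyl)-4aH-chromene-4,5-dione (racemic, transient) | COc1ccc(OC2=CC(=O)C3C(=O)C([Si](C)(C)C)=C(O[Si](C(C)C)(C(C)C)C(C)C)C(CC=C(C)C)=C3O2)cc1
F16 | step 7 | 5-hydroxy-2-(4-methoxyphenoxy)-8-(3-methylbut-2-enyl)-7-(triisopropylsilyloxy)-6-(trimethylsilyl)chromen-4-one | COc1ccc(Oc2cc(=O)c3c(O)c([Si](C)(C)C)c(O[Si](C(C)C)(C(C)C)C(C)C)c(CC=C(C)C)c3o2)cc1
F17 | step 5 | 2-(5-methylhex-4-enoyl)-6-(methylsulfanyl)-4H-pyran-4-one | CSc1cc(=O)cc(C(=O)CCC=C(C)C)o1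
F18 | step 5 | 2-(5-methylhex-4-enoyl)-6-(methylsulfonyl)-4H-pyran-4-one | CS(=O)(=O)c1cc(=O)cc(C(=O)CCC=C(C)C)o1
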